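## Structural features

The target is a single carbocycle, a cyclohexene numbered here C1 (CHOAc), C2 (=CH), C3 (=C, carrying the exocyclic C7H2OBz), C4 (CHOH), C5 (CHOBz) and C6 (CHOH); the oxygens are called O1, O4, O5, O6 and O7 after their carbons. The four stereocentres form an unbroken run C4–C5–C6–C1 with configurations 4S, 5R, 6S, 1R. O5 and O6 are cis to each other on one face (called the upper face below), and O1 and O4 lie on the lower face, each trans to its neighbour in the diol pair. The fragile elements are three esters on a polyol (the C5 benzoate can wander to the cis O6 or to O4, the C1 acetate to O6), an allylic acetate, an allylic primary benzoate, and a ring that is two eliminations away from an arene. The skeleton itself is trivial; the real difficulty is to set four stereocentres in one absolute sense and to tell five oxygens apart, two of which (O1, O4) are both allylic and two (O5, O6) both homoallylic and cis. The key step uses the fact that C1 and C4 are para-related oxygen-bearing ring carbons with C7 on C3 next to C4, the pattern of a 2-substituted hydroquinone diether. Anodic dearomatisation turns these two aryl ether carbons into two ketals of unequal reactivity, keeps C2=C3 and leaves C5=C6 free for dihydroxylation.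

## Logic of the disconnections

13 to 11 (through 12): the O5–C(=O)Ph bond is cut. The benzoate on one oxygen of a cis-diol is the last differentiation, and removing it leaves a triol with only the acetate and the C7 benzoate in place. The forward step must acylate O5 and not O6 or O4, which is asked of a cyclic orthoester across O5/O6 that opens to the ester on the axial oxygen.

11 to 10: the C4–H bond is cut, so the carbinol becomes an enone carbonyl and one stereocentre disappears. The forward reduction must deliver hydride to the upper face of C4, which the two hydroxyls on that face can direct.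

10 to 9: the C4 carbonyl is returned to its dimethyl ketal. This keeps C4 masked while the diol is installed and traces C4 back to an aryl ether carbon. The forward hydrolysis must spare two esters and must not trigger β-elimination.

9 to 8: the C5–O5 and C6–O6 bonds are cut together, removing two stereocentres and restoring a 1,4-diene. The forward oxidation must choose C5=C6 over C2=C3 and the face opposite the C1 acetate.

8 to 7: the O1–acetyl bond is cut. The acetate is placed while O1 is the only hydroxyl in the molecule, so no selectivity problem arises. The forward step only has to avoid acid.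

7 to 6: the C1–H bond is cut, giving an achiral cross-conjugated dienone. All chirality of the route is thereby reduced to one carbonyl face. The forward reduction must distinguish two flanks that differ only at the β-carbon, a task for an enzyme.

6 to 5: the C1 carbonyl is returned to a dimethyl ketal, giving a bisketal in which both para carbons are at the same oxidation level. The forward hydrolysis must open the C1 ketal and leave the C4 ketal, which the C3 substituent should ensure.

5 to 3 and 4: the two C–OMe bonds formed at C1 and C4 are cut, which rearomatises the ring and releases two molecules of 4. Every carbon, the C7 ester and both para oxygens are then found in a simple benzene derivative. The forward oxidation must attack the ring and not the side chain, and must not cleave the ester.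

3 to 1 and 2: the O7–C(=O)Ph bond is cut. The ester of the target is installed first and serves as its own protecting group.

## Other disconnections considered

Alternative 1: The ring is cut at C1–C2 and C3–C4, a [4+2] retron. The diene (1E,3E)-buta-1,3-diene-1,4-diyl diacetate A2 supplies C4, C5, C6 and C1 with both oxygens, and methyl 2-[(S)-p-tolylsulfinyl]acrylate A3 supplies C2, C3 and C7. The forward key step is a ZnCl2-promoted cycloaddition of A2 and A3 to the sulfinyl cyclohexene diacetate A1; later the sulfoxide would leave by syn-elimination to create C2=C3.
- In its favour: the carbocycle, the cis relation of O1 and O4 and the absolute configuration would all come from one step. On the control of C4 it is the better plan, because C4 is set by the diene geometry and not by a late reduction. It is at least the equal of the chosen plan for the later osmylation, since two acetates on one face would both steer the reagent to the other.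
- Against it: C7 arrives as a methyl ester, and its reduction would also attack both acetates, which forces protecting-group exchanges. O1 and O4 carry the same group although only O1 keeps an acetate in the target. The sulfoxide elimination must go toward C2 and not C4. A2 is a sluggish diene and A3 needs a stoichiometric chiral sulfur source.
- Comparison: structurally the chosen plan has C7 at the right oxidation level and O1/O4 differentiated by intrinsic ketal reactivity, where this plan must differentiate them by extra steps. Mechanistically a pericyclic step with auxiliary control is more predictable than an enzyme screen. In step count the alternative should be clearly longer than nine.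

Alternative 2: The ring is cut at C3–C4, together with the O–C7 bond of a fused isoxazoline. This leads back to the open-chain hept-6-enose oxime A5, which would be made from D-mannose A6. In the forward step the nitrile oxide generated from A5 adds to the terminal vinyl group and gives the cyclohexane-fused isoxazoline A4.
- In its favour: the configurations of C1, C5 and C6 come from the sugar A6, so no enantioselective step is needed; on certainty of absolute configuration this is the better plan. The cis O5/O6 pair is present from the start, and C4 appears in A4 as a C=N carbon that can be unveiled and reduced under the same hydroxyl direction as in the chosen plan, an equal point.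
- Against it: reaching A5 requires many protecting-group and chain-extension steps on A6. After the cycloaddition, N–O cleavage, loss of the C2 benzoate to form C2=C3, benzoylation of O7, acetylation of O1 and acetonide removal are still needed. The O5/O6 differentiation remains exactly the problem it is in the chosen plan.
- Comparison: structurally both plans end with the same late enone and the same end game. Mechanistically the dipolar cycloaddition is reliable but builds a stereocentre at C3 that is destroyed again. In step economy the chosen plan should be roughly half as long and uses no protecting group that is not part of the target.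

Alternative 3: The ring is cut at C4–C5 and C1–C6. The diene furan-3-ylmethyl benzoate A8 supplies C1 to C4 with C7, and the dienophile vinylene carbonate A9 supplies C5 and C6 with their oxygens. The forward key step is an endo [4+2] cycloaddition of A8 and A9 to the oxanorbornene carbonate A7, followed by opening of the oxygen bridge.
- In its favour: the two simple components A8 and A9 give, in one step, the carbocycle, the C7 benzoate, the C2=C3 alkene and the correct relative arrangement of O5/O6 against the bridge. In brevity of ring construction and in relative stereocontrol by geometry it is the better plan.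
- Against it: cycloadditions of a furan such as A8 with A9 are reversible and tend to give endo/exo mixtures, and A7 would be racemic without a resolution or a chiral promoter. Above all, the bridge of A7 holds one oxygen for two carbinol carbons. The opening must therefore break one C–O bond and make a new one at the same carbon with net retention (O1 and O4 are cis in the target), through an allyl cation that can also be attacked at C3. O1 versus O4 and O5 versus O6 would still have to be told apart.
- Comparison: structurally the chosen plan takes both O1 and O4 from the arene and never has to create a ring C–O bond at C1 or C4. Mechanistically the alternative trades an enzyme screen for an ionisation of uncertain regiochemistry and face selectivity. In step count it could be shorter only if the opening and the resolution both behave.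

Key step: step 2

Remark on the chemistry: methanol (4) is both reactant and solvent in step 2, and two molecules of it are built into 5. The enzyme of step 4 is assumed to come from screening a ketoreductase panel for hydride delivery to the Re face of C1.

## Route

Step 1
Reactants: 1 2,5-dimethoxybenzyl alcohol; 2 benzoyl chloride
Product: 3 2,5-dimethoxybenzyl benzoate
Conditions: Et3N, DMAP (cat.), CH2Cl2, 0 °C to rt
Reagents that add atoms: none
Why: Nucleophilic-catalysed acylation of a primary benzylic alcohol; the benzoate is the C7 ester of the target, so no separate protecting group is spent.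

Step 2
Reactants: 3 2,5-dimethoxybenzyl benzoate; 4 methanol
Product: 5 (3,3,6,6-tetramethoxycyclohexa-1,4-dien-1-yl)methyl benzoate
Conditions: undivided cell, graphite anode, Pt cathode, constant current (about 2.2–2.5 F/mol), Et4NOTs, 2,6-lutidine, MeOH, 0 °C
Reagents that add atoms: methanol (second equivalent, taken from the solvent), CO
Why: Anodic nuclear methoxylation of a 1,4-dimethoxyarene to a quinone bisketal is the closest known reaction type and is used here without change; overall 3 takes up two molecules of methanol and loses two electrons and two protons. The arene loses one electron at the carbon anode, methanol adds to the radical cation at a methoxy-bearing ring carbon, and loss of a proton plus a second electron transfer gives a methoxy-stabilised cyclohexadienyl cation that a second methanol traps at the para methoxy-bearing carbon; the two new C–O bonds therefore stand at C1 and C4 and the arene becomes the 1,4-diene. At the cathode methanol is reduced to H2 and methoxide, which balances the anodic protons, so the undivided cell stays near neutral. No ring is closed and no stereocentre is formed: 5 is achiral and carries C2=C3 and C5=C6 as the two alkenes used later. The step needs ring attack to win over side-chain oxidation and needs the benzoate to survive. The para-dimethoxy pattern puts the charge and spin of the radical cation on the oxygenated ring carbons, and the acyloxy group makes the C7 hydrogens poor donors. Ester methanolysis is held back by the neutral tosylate electrolyte, the lutidine buffer, the low temperature and by stopping at the required charge; the same buffer and a basic work-up protect the ketals from acid.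

Step 3
Reactants: 5 (3,3,6,6-tetramethoxycyclohexa-1,4-dien-1-yl)methyl benzoate
Product: 6 (6,6-dimethoxy-3-oxocyclohexa-1,4-dien-1-yl)methyl benzoate
Conditions: AcOH, H2O, acetone, 0 °C
Reagents that add atoms: water, O
Why: Acid-catalysed ketal hydrolysis; the C1 ketal ionises faster because its oxocarbenium ion is an allyl cation with one terminus on the substituted C3 and because it is the less crowded ketal, and once the C1 ketone exists the dienone deactivates the C4 ketal, so the reaction should stop at the monoketal.

Step 4
Reactants: 6 (6,6-dimethoxy-3-oxocyclohexa-1,4-dien-1-yl)methyl benzoate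
Product: 7 [(3S)-3-hydroxy-6,6-dimethoxycyclohexa-1,4-dien-1-yl]methyl benzoate
Conditions: ketoreductase (panel enzyme delivering hydride to the Re face of C1), NADP+ (cat.), i-PrOH (10% v/v), KH2PO4/K2HPO4 buffer pH 7.5, DMSO (5% v/v), 30 °C
Reagents that add atoms: none
Why: Enzymatic carbonyl reduction of a cyclic conjugated ketone with cofactor recycling by isopropanol; the active site tells the two flanks apart by the benzoyloxymethyl arm on C3 and puts hydride on the upper (Re) face of C1, which sets C1 (S here, R in the target after the priority change) with O1 on the lower face. The near-neutral buffer keeps the acid-labile dienol ketal from aromatising.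

Step 5
Reactants: 7 [(3S)-3-hydroxy-6,6-dimethoxycyclohexa-1,4-dien-1-yl]methyl benzoate
Product: 8 [(3S)-3-acetoxy-6,6-dimethoxycyclohexa-1,4-dien-1-yl]methyl benzoate
Conditions: Ac2O, pyridine, DMAP (cat.), CH2Cl2, 0 °C
Reagents that add atoms: acetic anhydride, CC(=O)OC(C)=O
Why: Nucleophilic-catalysed acetylation of the only hydroxyl in the molecule; basic anhydrous conditions prevent ionisation of the dienyl ketal, and C1 keeps its configuration because its C–O bond is not broken.

Step 6
Reactants: 8 [(3S)-3-acetoxy-6,6-dimethoxycyclohexa-1,4-dien-1-yl]methyl benzoate
Product: 9 [(3R,4R,5S)-3-acetoxy-4,5-dihydroxy-6,6-dimethoxycyclohex-1-en-1-yl]methyl benzoate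
Conditions: OsO4 (2 mol%), NMO (1.2 equiv), acetone/H2O (8:1), 0 °C to rt; Na2SO3 quench
Reagents that add atoms: N-methylmorpholine N-oxide, C[N+]1([O-])CCOCC1; water, O; osmium tetroxide (catalytic oxygen carrier), O=[Os](=O)(=O)=O
Why: Catalytic syn-dihydroxylation by [3+2] addition of OsO4 and hydrolysis of the osmate ester; the reagent should add to C5=C6 from the face opposite the allylic C1 acetate (the usual anti preference for allylic oxygen substituents), which sets C5 and C6 together with O5 and O6 on the upper face. C2=C3 should react more slowly because it carries a third allylic oxygen (the C7 benzoate) and a fully substituted C3 beside the ketal.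

Step 7
Reactants: 9 [(3R,4R,5S)-3-acetoxy-4,5-dihydroxy-6,6-dimethoxycyclohex-1-en-1-yl]methyl benzoate
Product: 10 [(3R,4R,5S)-3-acetoxy-4,5-dihydroxy-6-oxocyclohex-1-en-1-yl]methyl benzoate
Conditions: TFA, H2O, CH2Cl2, 0 °C
Reagents that add atoms: water, O
Why: Acid-catalysed hydrolysis of an allylic dimethyl ketal to the enone; with C5=C6 gone no aromatisation path is open, both esters tolerate brief cold aqueous acid, and acidic conditions avoid base-induced β-elimination of O6 and acyl shift from O1 to O6.

Step 8
Reactants: 10 [(3R,4R,5S)-3-acetoxy-4,5-dihydroxy-6-oxocyclohex-1-en-1-yl]methyl benzoate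
Product: 11 [(3R,4R,5R,6S)-3-acetoxy-4,5,6-trihydroxycyclohex-1-en-1-yl]methyl benzoate
Conditions: Me4NBH(OAc)3 (5 equiv), MeCN/AcOH (1:1), −30 to −20 °C
Reagents that add atoms: none
Why: Evans–Saksena hydroxyl-directed reduction; ligand exchange ties boron to O5 or O6, and hydride is delivered within the complex to the upper face of the C4 carbonyl, giving the carbinol with O4 on the lower face (4,5-trans, 4,6-anti, 4S). The reagent does not reduce esters or undirected carbonyls, and the acidic medium suppresses elimination and acyl migration.

Step 9
Reactants: 11 [(3R,4R,5R,6S)-3-acetoxy-4,5,6-trihydroxycyclohex-1-en-1-yl]methyl benzoate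
Product: 13 [(3R,4S,5R,6S)-3-acetoxy-5-(benzoyloxy)-4,6-dihydroxycyclohex-1-en-1-yl]methyl benzoate (CNP0169028.1), via cyclic 5,6-orthobenzoate 12 (not isolated)
Conditions: PhC(OMe)3 (1.3 equiv), CSA (cat.), MeCN, rt; then AcOH/H2O (4:1), 0 °C to rt
Reagents that add atoms: trimethyl orthobenzoate, COC(OC)(OC)c1ccccc1; water, O
Why: Orthoester exchange should close a 2-methoxy-2-phenyl-1,3-dioxolane only across the cis O5/O6 pair, and mild aqueous acid opens such cyclic orthoesters to the ester on the axial oxygen and the free equatorial hydroxyl. A(1,2) strain between C7 and the C4 substituent holds O4 pseudoaxial in the half-chair, which makes the trans-related O5 axial and O6 equatorial, so the benzoate should end on O5; no stereocentre is touched.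

## Compound list

1 | 2,5-dimethoxybenzyl alcohol | COc1ccc(OC)c(CO)c1 | starting material
2 | benzoyl chloride | O=C(Cl)c1ccccc1 | starting material
3 | 2,5-dimethoxybenzyl benzoate | COc1ccc(OC)c(COC(=O)c2ccccc2)c1 | intermediate
4 | methanol | CO | starting material
5 | (3,3,6,6-tetramethoxycyclohexa-1,4-dien-1-yl)methyl benzoate | COC1(OC)C=CC(OC)(OC)C(COC(=O)c2ccccc2)=C1 | intermediate
6 | (6,6-dimethoxy-3-oxocyclohexa-1,4-dien-1-yl)methyl benzoate | O=C1C=CC(OC)(OC)C(COC(=O)c2ccccc2)=C1 | intermediate
7 | [(3S)-3-hydroxy-6,6-dimethoxycyclohexa-1,4-dien-1-yl]methyl benzoate | O[C@@H]1C=C(COC(=O)c2ccccc2)C(OC)(OC)C=C1 | intermediate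
8 | [(3S)-3-acetoxy-6,6-dimethoxycyclohexa-1,4-dien-1-yl]methyl benzoate | CC(=O)O[C@@H]1C=C(COC(=O)c2ccccc2)C(OC)(OC)C=C1 | intermediate
9 | [(3R,4R,5S)-3-acetoxy-4,5-dihydroxy-6,6-dimethoxycyclohex-1-en-1-yl]methyl benzoate | CC(=O)O[C@@H]1C=C(COC(=O)c2ccccc2)C(OC)(OC)[C@@H](O)[C@H]1O | intermediate
10 | [(3R,4R,5S)-3-acetoxy-4,5-dihydroxy-6-oxocyclohex-1-en-1-yl]methyl benzoate | CC(=O)O[C@@H]1C=C(COC(=O)c2ccccc2)C(=O)[C@@H](O)[C@H]1O | intermediate
11 | [(3R,4R,5R,6S)-3-acetoxy-4,5,6-trihydroxycyclohex-1-en-1-yl]methyl benzoate | CC(=O)O[C@@H]1C=C(COC(=O)c2ccccc2)[C@H](O)[C@@H](O)[C@H]1O | intermediate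
12 | cyclic methyl orthobenzoate of 11 across O5 and O6, not isolated (2-methoxy-2-phenyl-1,3-dioxolane cis-fused at C5/C6; C1 R, C4 S, C5 R, C6 S; both epimers at the orthoester carbon) | CC(=O)O[C@@H]1C=C(COC(=O)c2ccccc2)[C@H](O)[C@H]3OC(OC)(c4ccccc4)O[C@@H]13 | intermediate
13 | [(3R,4S,5R,6S)-3-acetoxy-5-(benzoyloxy)-4,6-dihydroxycyclohex-1-en-1-yl]methyl benzoate | CC(=O)O[C@@H]1C=C(COC(=O)c2ccccc2)[C@H](O)[C@@H](OC(=O)c2ccccc2)[C@H]1O | target

## Step count and least certain steps

Total step count: 9. Longest linear sequence: 9 steps (1 to 13).

Step 2 (key step). The most likely failure is loss of the benzoate by transesterification with methoxide formed at the cathode, together with some oxidation at the C7 side chain; both follow from running an ester in methanol under current. Fallback: the order of acylation and dearomatisation is reversed. Setting out from 1, electrolysis in 4 in the ordinary basic medium (KOH, MeOH, carbon anode, 0 °C), where no ester is present, should give (3,3,6,6-tetramethoxycyclohexa-1,4-dien-1-yl)methanol F1. Benzoylation of F1 with 2 (Et3N, DMAP, CH2Cl2) returns to the route at 5.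

Step 4. The most likely failure is poor enantioface discrimination, because both carbonyl flanks are CH= groups that differ only at the β-carbon; slow turnover caused by the bulky ketal is a second possibility. Fallback: setting out from 6, a Luche reduction (NaBH4, CeCl3·7H2O, MeOH, −78 °C) gives the racemic dienol [3-hydroxy-6,6-dimethoxycyclohexa-1,4-dien-1-yl]methyl benzoate F2. Lipase-catalysed kinetic resolution (immobilised Candida antarctica lipase B, vinyl acetate, tert-butyl methyl ether) is expected, by the usual size model for secondary alcohols, to acetylate the R enantiomer to [(3R)-3-acetoxy-6,6-dimethoxycyclohexa-1,4-dien-1-yl]methyl benzoate F3 and to leave the S alcohol, which is 7; the route is rejoined at 7. Should the enzyme prefer the other enantiomer, the acetate formed would be 8 itself. The cost is the loss of half the material.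

Step 6. The most likely failure is a shift of the acetyl group from O1 to the new O6 hydroxyl in the amine-containing aqueous medium, together with incomplete preference for the face opposite the acetate; some osmylation of C2=C3 is also possible. Fallback: the acetate is replaced by a group that is bulkier and cannot migrate, and is put back after the diol is masked. Setting out from 7, silylation (TBSCl, imidazole, DMF) gives [(3S)-3-(tert-butyldimethylsilyloxy)-6,6-dimethoxycyclohexa-1,4-dien-1-yl]methyl benzoate F4. Osmylation (OsO4 cat., NMO) gives the diol [(3R,4R,5S)-3-(tert-butyldimethylsilyloxy)-4,5-dihydroxy-6,6-dimethoxycyclohex-1-en-1-yl]methyl benzoate F5. Acetalisation (2,2-dimethoxypropane, PPTS) gives the 5,6-O-isopropylidene silyl ether F6. Desilylation (Bu4NF buffered with AcOH, THF, 0 °C) gives the 5,6-O-isopropylidene C1 alcohol F7. Acetylation (Ac2O, pyridine) gives the 5,6-O-isopropylidene C1 acetate F8. Aqueous TFA then removes acetonide and ketal together and returns to the route at 10. This detour does not alter the intrinsic preference between the two alkenes, which rests on the extra allylic benzoate at C3.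

Step 9. The most likely failure is opening of the orthoester toward the O6 benzoate, or toward a mixture, because the half-chair can invert and the axial preference is then less clear-cut; benzoyl migration between the cis O5 and O6 during work-up would have the same effect. Fallback: O6 is blocked and O5 acylated before C4 is unveiled. Setting out from 9, silylation of the less hindered hydroxyl (TBSCl, imidazole, DMF, 0 °C) gives [(3R,4R,5S)-3-acetoxy-4-(tert-butyldimethylsilyloxy)-5-hydroxy-6,6-dimethoxycyclohex-1-en-1-yl]methyl benzoate F9. Benzoylation of the remaining hydroxyl next to the ketal (BzCl, pyridine, DMAP) gives [(3R,4S,5S)-3-acetoxy-5-(benzoyloxy)-4-(tert-butyldimethylsilyloxy)-6,6-dimethoxycyclohex-1-en-1-yl]methyl benzoate F10. Aqueous TFA removes ketal and silyl ether to give [(3R,4S,5S)-3-acetoxy-5-(benzoyloxy)-4-hydroxy-6-oxocyclohex-1-en-1-yl]methyl benzoate F11. Reduction with Me4NBH(OAc)3, now directed by O6 alone in the 1,3-anti sense, returns to the route at 13.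

## Further compounds

F1 | step 2 | (3,3,6,6-tetramethoxycyclohexa-1,4-dien-1-yl)methanol | COC1(OC)C=CC(OC)(OC)C(CO)=C1
F2 | step 4 | racemic [3-hydroxy-6,6-dimethoxycyclohexa-1,4-dien-1-yl]methyl benzoate | OC1C=C(COC(=O)c2ccccc2)C(OC)(OC)C=C1
F3 | step 4 | [(3R)-3-acetoxy-6,6-dimethoxycyclohexa-1,4-dien-1-yl]methyl benzoate | CC(=O)O[C@H]1C=C(COC(=O)c2ccccc2)C(OC)(OC)C=C1
F4 | step 6 | [(3S)-3-(tert-butyldimethylsilyloxy)-6,6-dimethoxycyclohexa-1,4-dien-1-yl]methyl benzoate | CC(C)(C)[Si](C)(C)O[C@@H]1C=C(COC(=O)c2ccccc2)C(OC)(OC)C=C1
F5 | step 6 | [(3R,4R,5S)-3-(tert-butyldimethylsilyloxy)-4,5-dihydroxy-6,6-dimethoxycyclohex-1-en-1-yl]methyl benzoate | CC(C)(C)[Si](C)(C)O[C@@H]1C=C(COC(=O)c2ccccc2)C(OC)(OC)[C@@H](O)[C@H]1O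
F6 | step 6 | 5,6-O-isopropylidene acetal of F5 (C1 silyl ether, C4 dimethyl ketal) | CC(C)(C)[Si](C)(C)O[C@@H]1C=C(COC(=O)c2ccccc2)C(OC)(OC)[C@H]3OC(C)(C)O[C@@H]13
F7 | step 6 | 5,6-O-isopropylidene C1 alcohol (desilylated F6) | O[C@@H]1C=C(COC(=O)c2ccccc2)C(OC)(OC)[C@H]3OC(C)(C)O[C@@H]13
F8 | step 6 | 5,6-O-isopropylidene C1 acetate (acetylated F7) | CC(=O)O[C@@H]1C=C(COC(=O)c2ccccc2)C(OC)(OC)[C@H]3OC(C)(C)O[C@@H]13
F9 | step 9 | [(3R,4R,5S)-3-acetoxy-4-(tert-butyldimethylsilyloxy)-5-hydroxy-6,6-dimethoxycyclohex-1-en-1-yl]methyl benzoate | CC(=O)O[C@@H]1C=C(COC(=O)c2ccccc2)C(OC)(OC)[C@@H](O)[C@H]1O[Si](C)(C)C(C)(C)C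
F10 | step 9 | [(3R,4S,5S)-3-acetoxy-5-(benzoyloxy)-4-(tert-butyldimethylsilyloxy)-6,6-dimethoxycyclohex-1-en-1-yl]methyl benzoate | CC(=O)O[C@@H]1C=C(COC(=O)c2ccccc2)C(OC)(OC)[C@@H](OC(=O)c3ccccc3)[C@H]1O[Si](C)(C)C(C)(C)C
F11 | step 9 | [(3R,4S,5S)-3-acetoxy-5-(benzoyloxy)-4-hydroxy-6-oxocyclohex-1-en-1-yl]methyl benzoate | CC(=O)O[C@@H]1C=C(COC(=O)c2ccccc2)C(=O)[C@@H](OC(=O)c3ccccc3)[C@H]1O
A1 | alternative 1 | methyl 2,5-diacetoxy-1-(p-tolylsulfinyl)cyclohex-3-ene-1-carboxylate (ester cis to the neighbouring acetate) | CC(=O)O[C@@H]1C[C@@](C(=O)OC)([S@@](=O)c2ccc(C)cc2)[C@H](OC(C)=O)C=C1
A2 | alternative 1 | (1E,3E)-buta-1,3-diene-1,4-diyl diacetate | CC(=O)O/C=C/C=C/OC(C)=O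
A3 | alternative 1 | methyl 2-[(S)-p-tolylsulfinyl]acrylate | C=C(C(=O)OC)[S@@](=O)c1ccc(C)cc1
A4 | alternative 2 | cyclohexane-fused isoxazoline with C1–OH, C2–OBz and the C5/C6 acetonide | O[C@@H]1[C@H](OC(=O)c2ccccc2)[C@H]2CON=C2[C@@H](OC(C)(C)O3)[C@H]13
A5 | alternative 2 | open-chain hept-6-enose oxime (C5/C6 acetonide, C1–OH, C2–OBz, terminal vinyl) | C=C[C@@H](OC(=O)c1ccccc1)[C@@H](O)[C@@H]2OC(C)(C)O[C@@H]2C=NO
A6 | alternative 2 | D-mannose | O=C[C@@H](O)[C@@H](O)[C@H](O)[C@H](O)CO
A7 | alternative 3 | endo 5-(benzoyloxymethyl)-7-oxabicyclo[2.2.1]hept-5-ene-2,3-diyl carbonate | O1[C@@H]2C=C(COC(=O)c3ccccc3)[C@H]1[C@@H](OC(=O)O4)[C@H]24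
A8 | alternative 3 | furan-3-ylmethyl benzoate | O=C(OCc1ccoc1)c1ccccc1
A9 | alternative 3 | vinylene carbonate | O=C1OC=CO1
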